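The pitfall in this flask is to read the gap in the percentages as J. At 90.0 min of Sunday's run, Q, G and D leave 28.2% of the Q charged unseen, and as J that gap would put 2.16 L per Q into adducts, more than the 1.80 equiv charged.

| setting | Sunday's | flask |
|---|---|---|
| Q | 1.5 M | 1.5 M |
| L | 1.8 equiv | 1.80 equiv |
| remark | the very flask that is asked about, followed so far |  |
| time |  | 20 h |

Sunday's run (percent of the Q charged)

| time / min | Q / % | G / % | D / % |
|---|---|---|---|
| 20.0 | 9.3 | 5.0 | 52.6 |
| 40.0 | 6.6 | 3.9 | 60.2 |
| 60.0 | 6.1 | 3.8 | 62.1 |
| 80.0 | 5.4 | 3.2 | 63.3 |
| 90.0 | 4.6 | 3.0 | 64.2 |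

(scatter of a reading: 0.5 percentage points)

- how much Q there is at 20 h, in percent of the Q charged
- how much G there is at 20 h, in percent of the Q charged
- how much D there is at 20 h, in percent of the Q charged
- how much J there is at 20 h, in percent of the Q charged



The same reading gives a better measure, the room, 16.2% of the Q charged, as a reading: the L charged less the L held in G and D, divided by 3, an upper mark on the Q that has taken 3 L.

The dispute is over what happens to this room. The forecast has the creep going on and J below the room: Q 2.5%, G 1.5%, D 68%, J 14%, in its words “J is then limited by the L balance”.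

I take the other side. Each adduct step takes one L, so I expect its rate to follow c_L. The L going into G and D per minute falls by a factor of 6.22 from the interval 20.0 min to 40.0 min to the interval 60.0 min to 90.0 min, as a reading. So I hold this flask near its last readings, Q 4.6%, G 3.0%, D 64.2%. The room I take as a ceiling on J, since something unseen may hold L too, and I give J no figure of its own.

This flask gives Q 4.57%, G 2.83%, D 64.7% and J 6.06%, so J stands 7.9 percentage points below the forecast.

Q + L → G (k = 0.00203 M⁻¹ s⁻¹); L + G → D (k = 0.00377 M⁻¹ s⁻¹); L + D → J (k = 1.16 × 10⁻⁴ M⁻¹ s⁻¹); J ⇌ E (K = 1.63, k = 0.0183 s⁻¹); Q ⇌ X (K = 2.62, k = 0.00797 s⁻¹) The forecast's creep has its region while L lasts: L, the limiting reagent, is 1.51% of its own charge at 2.00 h and 0% at 10.0 h. In this flask J and E together hold 15.9% at 20.0 h, about the room of 16.2%. In the flask with 0.450 equiv of L, the room from its G and D is 0.399%, with J 0.152% and E 0.247%.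

(The readings were generated by integration from invented constants; the scatter is artificial.)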